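Set two amounts side by side: the target the east flask had made when it went flat, 48 % of the starting material as read, and the catalyst it was given, 0.47 mol%. The first is far larger.

| setting | east | north-west | flask |
|---|---|---|---|
| starting material | 10 mM | 10 mM | 10 mM |
| second substrate | 0.50 equiv | 0.75 equiv | 0.500 equiv |
| partner | 1.1 equiv | 1.1 equiv | 1.10 equiv |
| free catalyst | 0.47 mol% | 0.47 mol% | 0.47 mol% |
| remark | the very flask that is asked about, followed so far | run made earlier |  |
| time |  |  | 40 min |

- east (time / min: target / %): 6.00: 48; 12.0: 47; 20.0: 48; 25.0: 48
- north-west (time / s: target / %): 20.0: 11; 40.0: 19; 60.0: 25; 80.0: 32

(standard deviation of a reading: 1.5 percentage points)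

- target that was removed still counts
- additions bring no volume worth counting

- autumn: at 40 min take out 90 % of the target then present, then wait 12 min
- midnight: at 40 min add partner, 50.0 % of the amount charged, then wait 12 min
- summer: at 40 min add free catalyst, 100 % of the amount charged, then wait 12 min
- dawn: change nothing and wait 12 min more

- target, in percent of the starting material first charged, at 40 min
- the remedy with the largest gain of target, or "none" below 2 percentage points (autumn / midnight / summer / dawn / none)
- target present, with what was taken out counted in, in percent of the starting material first charged, after midnight
- target present, with what was taken out counted in, in percent of the starting material first charged, after summer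

The ratio of those two amounts, as read, is 102 rounds to target per catalyst, a turnover number. My own reckoning reads the flat line as a catalyst that has stopped working. Follow one catalyst molecule: at each round it either meets partner and goes on, or it dies, so its chance of going on should grow with [partner]. I therefore carry the turnover budget per equivalent of partner 92.8. Both runs hold the same partner charge, so this is a supposition the readings can't test. It gives about 48 % at 40 min, and it makes summer the best remedy, well past the 2 percentage points mark but below the first charge's 48 %, with the partner thinned by the target already made.

The forecast gives 48 % now, none as best remedy, 48.3 % after midnight and 48.8 % after summer, holding that “every remedy is capped at 50%”.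

The flask gives 47.7 %, 47.7 % after midnight and 59.7 % after summer, so the best remedy is summer, with a gain of 12 points.

    starting material + free catalyst ⇌ catalyst intermediate A (K = 79.0 M⁻¹, k = 440 M⁻¹ s⁻¹)
    partner + catalyst intermediate A → free catalyst + target (k = 1700 M⁻¹ s⁻¹)
    second substrate + free catalyst ⇌ catalyst intermediate B (K = 220 M⁻¹, k = 4000 M⁻¹ s⁻¹)
    partner + catalyst intermediate B → free catalyst + second product (k = 720 M⁻¹ s⁻¹)
    catalyst intermediate A → spent catalyst (k = 0.0830 s⁻¹)

At 40.0 min the east flask holds spent catalyst at 100 % of the catalyst charged, beside starting material at 51.9 % of its own charge. Take away the passing of catalyst intermediate A into spent catalyst and summer's gain falls from 12 points to 0 points, which is a part of the picture, not its main reason. In summer the fresh catalyst finds partner at 19.7 % of the partner charged, so the budget promises 9.5 points against the 12 points found.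

Now take a neighbour charged with 0.440 equiv of partner, all else as in the east flask: the budget gives 19.2 %, and the computed flask gives 19.4 %, with spent catalyst at 100 %.

(The readings are calculated with constants of no real substance.)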